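**Plan**
- Retrosynthetic cuts, in order: the two C–C bonds that join ring B of the naphthazarin to the quinone ring; the angelate O–acyl bond; a C–CO2H bond at cyclobutane C3; the cyclobutane bonds C1–C4 and C2–C3 together; the enol ester O–acyl bond; the aryl–CO bond.
- Enabling feature: the oxygen on the quaternary cyclobutane carbon C1 (the carbon carrying the aryl ring; C2 = CMe2, C3 and C4 = CH2) can anchor an acryloyl group. Its CH2 and CH become C4 and C3, and its carbonyl bridges C3 to that oxygen as the γ-lactone ring of a 2-oxabicyclo[2.1.1]hexan-3-one, later expelled as CO2.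
- Forward order: aryl isopropyl ketone, enol acrylate, then cyclobutane and bridging lactone in one sensitised crossed [2+2]; lactone opening, resolution, decarboxylation; angelate; benzoquinone; ring B last by Diels–Alder reaction and aromatisation.
- Stereochemistry: C1, the only stereocentre, arises in the photocycloaddition as a racemate. The (R) series is selected by crystallising the 1-phenylethylammonium salt of the ring-opened hydroxy acid, and no later step breaks a bond at C1. The Z alkene comes with angelic acid and is kept by base-only acylation.

Key step: step 3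

Remark on the target: a naphthazarin is a pair of fast-exchanging tautomers; the target is written with the side chain on the quinoid ring, as in the structure asked for.
Remark on the resolution: which enantiomer of 1-phenylethylamine gives the less soluble salt with the (1S,3R)-acid cannot be foreseen; it is fixed in a first screen of both, and the route is written for that enantiomer.

**Route**

Step 1
Reactants: 1 1,4-dimethoxybenzene; 2 isobutyryl chloride
Product: 3 1-(2,5-dimethoxyphenyl)-2-methylpropan-1-one
Conditions: AlCl3 (1.1 equiv), CH2Cl2, 0 °C to rt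
Reagents that add atoms: isobutyryl chloride (2), CC(C)C(=O)Cl
Why: Friedel–Crafts acylation, in which all four ring positions of 1 are equivalent, the aryl ketone formed is deactivated against a second acylation, and the low temperature with only a slight excess of AlCl3 should spare the ortho methyl ether.

Step 2
Reactants: 3 1-(2,5-dimethoxyphenyl)-2-methylpropan-1-one; 4 acryloyl chloride
Product: 6 1-(2,5-dimethoxyphenyl)-2-methylprop-1-en-1-yl prop-2-enoate, via potassium enolate 5 (not isolated)
Conditions: KN(SiMe3)2 (1.05 equiv), THF, −78 °C; then cannulated into acryloyl chloride (1.5 equiv), THF, −78 °C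
Reagents that add atoms: acryloyl chloride (4), C=CC(=O)Cl
Why: O-acylation of a ketone enolate, in which 3 has a single enolisable hydrogen, the fully substituted potassium enolate is shielded at carbon and should be captured at oxygen by the hard acyl chloride, inverse addition at low temperature limits Michael addition to the acrylate formed, and the CMe2 terminus leaves no alkene geometry to control.

Step 3
Reactants: 6 1-(2,5-dimethoxyphenyl)-2-methylprop-1-en-1-yl prop-2-enoate
Product: 7 racemic (1R,4S)-1-(2,5-dimethoxyphenyl)-5,5-dimethyl-2-oxabicyclo[2.1.1]hexan-3-one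
Conditions: thioxanthone (10 mol %), degassed MeCN (0.01 M), 385 nm LEDs, 45 °C, flow reactor
Reagents that add atoms: none
Why: Proposed new method: triplet energy transfer from thioxanthone (6 itself is transparent at 385 nm) should turn the aryl enol ester into a twisted styrene-type 1,2-diradical, which in the s-cis ester rotamer (helped by the polar solvent and the warm bath) bonds through its aryl-bearing carbon to the acrylate CH2, giving a 1,4-diradical (tertiary at CMe2, α-acyl at the former acrylate CH) that couples after intersystem crossing. The closest known reaction type is the sensitised crossed intramolecular [2+2] photocycloaddition of 2-aryl-1,5-dienes and their allyl vinyl ether analogues to bicyclo[2.1.1]hexanes and 2-oxabicyclo[2.1.1]hexanes; an ester as the two-atom tether is the untested element. The γ-lactone closes first as a five-membered ring (rule of five; 5-endo-trig seen from the benzylic radical, and if CMe2 bonded to the acrylate CH first it would be a 5-exo-trig closure leading to the same product), and the cyclobutane closes second by 1,4-diradical recombination. The two new stereocentres are the bridgeheads C1 and C4, whose relative configuration is dictated by the one-atom bridges (only the cis-1,3 junction can exist), while nothing controls the absolute sense, so 7 should form as a racemate that step 5 resolves. The step needs crossed rather than straight regiochemistry, which the two-atom tether secures because the straight mode would require a four-membered first closure to a bicyclo[2.2.0] β-lactone, and it needs cycloaddition to outrun polymerisation and 1,3-acyl shift, which dilution, long-wavelength sensitisation and the CMe2 terminus (unproductive triplet decay can only return 6, there being no alkene geometry to lose) are meant to secure.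

Step 4
Reactants: 7 racemic (1R,4S)-1-(2,5-dimethoxyphenyl)-5,5-dimethyl-2-oxabicyclo[2.1.1]hexan-3-one
Product: 8 racemic (1S,3R)-3-(2,5-dimethoxyphenyl)-3-hydroxy-2,2-dimethylcyclobutane-1-carboxylic acid
Conditions: LiOH·H2O (3 equiv), THF/H2O (3:1), 0 °C to rt; then 1 M HCl to pH 3–4, 0 °C
Reagents that add atoms: lithium hydroxide, [Li+].[OH-]
Why: Saponification by acyl–oxygen cleavage of a strained bridged γ-lactone, in which release of ring strain should make opening irreversible and, since no bond at either ring stereocentre is broken, the hydroxyl and carboxyl groups stay cis.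

Step 5
Reactants: 8 racemic (1S,3R)-3-(2,5-dimethoxyphenyl)-3-hydroxy-2,2-dimethylcyclobutane-1-carboxylic acid; 9 1-phenylethylamine
Product: 10 1-phenylethylammonium (1S,3R)-3-(2,5-dimethoxyphenyl)-3-hydroxy-2,2-dimethylcyclobutane-1-carboxylate
Conditions: 1-phenylethylamine (0.5 equiv) of the handedness that delivers the (1S,3R)-acid as the less soluble salt, EtOAc/EtOH, 70 °C to rt; recrystallised from EtOH to constant rotation
Reagents that add atoms: 1-phenylethylamine (9), CC(N)c1ccccc1
Why: Classical resolution through diastereomeric salts by the half-equivalent method, in which the less soluble salt is expected to carry one enantiomer of the acid, its absolute configuration being read from an X-ray structure with the amine centre as internal reference.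

Step 6
Reactants: 10 1-phenylethylammonium (1S,3R)-3-(2,5-dimethoxyphenyl)-3-hydroxy-2,2-dimethylcyclobutane-1-carboxylate
Product: 13 (1R)-1-(2,5-dimethoxyphenyl)-2,2-dimethylcyclobutan-1-ol, via free hydroxy acid 11 (not isolated), via Barton ester 12 (not isolated)
Conditions: 0.5 M HCl, EtOAc, 0 °C; then 1-hydroxypyridine-2(1H)-thione (1.2 equiv), DCC (1.2 equiv), DMAP (0.1 equiv), CH2Cl2, 0 °C to rt, dark; then t-BuSH (10 equiv), tungsten lamp, rt
Reagents that add atoms: none
Why: Barton reductive decarboxylation, in which the O-acyl thiohydroxamate fragments in a radical chain to CO2 and a secondary cyclobutyl radical that takes hydrogen from the thiol far faster than a cyclobutyl radical opens, so the carboxyl-bearing centre becomes a CH2 while the carbinol centre is not involved, and the cis tertiary hydroxyl should stay free because closing the strained bridged lactone cannot compete with ester formation.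

Step 7
Reactants: 13 (1R)-1-(2,5-dimethoxyphenyl)-2,2-dimethylcyclobutan-1-ol; 14 angelic acid
Product: 17 (1R)-1-(2,5-dimethoxyphenyl)-2,2-dimethylcyclobutyl (2Z)-2-methylbut-2-enoate, via angelic anhydride 15 (not isolated), via lithium alkoxide 16 (not isolated)
Conditions: angelic acid (2.4 equiv), DCC (1.2 equiv), CH2Cl2, 0 °C to rt, filtered; separately 13, LiN(SiMe3)2 (1.1 equiv), THF, −78 to 0 °C; anhydride solution added, 0 °C to rt; H2O
Reagents that add atoms: angelic acid (14), C/C=C(/C)C(=O)O
Why: Acylation of a preformed lithium alkoxide with the symmetrical anhydride, the stereoconservative way to angelates, in which the congested tertiary hydroxyl is made nucleophilic as its alkoxide, no acid, acyl chloride or nucleophilic amine is present to isomerise the Z enoate to the tiglate, and the C–O bond at the stereocentre is not broken.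

Step 8
Reactants: 17 (1R)-1-(2,5-dimethoxyphenyl)-2,2-dimethylcyclobutyl (2Z)-2-methylbut-2-enoate
Product: 18 (1R)-1-(3,6-dioxocyclohexa-1,4-dien-1-yl)-2,2-dimethylcyclobutyl (2Z)-2-methylbut-2-enoate
Conditions: (NH4)2Ce(NO3)6 (2.5 equiv), MeCN/H2O (3:1), 0 °C
Reagents that add atoms: water, O
Why: Oxidative demethylation of a hydroquinone dimethyl ether, in which two one-electron oxidations of the electron-rich arene and ipso attack of water release methanol and give the p-benzoquinone, while the electron-poor angelate alkene and the acylated tertiary oxygen (no free cyclobutanol that could open oxidatively) should be untouched.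

Step 9
Reactants: 19 succinic anhydride
Product: 20 2,5-bis(trimethylsilyloxy)furan
Conditions: Me3SiCl (2.5 equiv), Et3N (2.5 equiv), ZnCl2 (5 mol %), MeCN, rt to 45 °C; filtered and distilled
Reagents that add atoms: chlorotrimethylsilane, C[Si](C)(C)Cl
Why: Double O-silylation of the anhydride (silyl ketene acetal formation), driven by formation of the aromatic furan.

Step 10
Reactants: 18 (1R)-1-(3,6-dioxocyclohexa-1,4-dien-1-yl)-2,2-dimethylcyclobutyl (2Z)-2-methylbut-2-enoate; 20 2,5-bis(trimethylsilyloxy)furan
Product: 22 (1R)-1-(5,8-dihydroxy-1,4-dioxo-1,4-dihydronaphthalen-2-yl)-2,2-dimethylcyclobutyl (2Z)-2-methylbut-2-enoate (CNP0326301.1), via oxa-bridged cycloadduct 21 (not isolated)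
Conditions: 20 (1.3 equiv), CH2Cl2, −78 °C to rt; then 0.1 M HCl, THF, 0 °C
Reagents that add atoms: 2,5-bis(trimethylsilyloxy)furan (20), C[Si](C)(C)Oc1ccc(O[Si](C)(C)C)o1
Why: Diels–Alder reaction of the electron-rich bis(silyloxy)furan with the quinone at its unsubstituted C4=C5 bond (the other double bond carries the quaternary cyclobutyl group), after which the bridged bis-silyl ketal should lose both silyl groups and its oxygen bridge on mild acid work-up to a 5,8-dione whose enolisation gives the naphthazarin, the carbinol stereocentre being untouched.

**Compound list**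

1 | 1,4-dimethoxybenzene | COc1ccc(OC)cc1 | starting material
2 | isobutyryl chloride (2-methylpropanoyl chloride) | CC(C)C(=O)Cl | starting material
3 | 1-(2,5-dimethoxyphenyl)-2-methylpropan-1-one | CC(C)C(=O)c1cc(OC)ccc1OC | intermediate
4 | acryloyl chloride | C=CC(=O)Cl | starting material
5 | potassium 1-(2,5-dimethoxyphenyl)-2-methylprop-1-en-1-olate (formed in the flask, not isolated) | CC(C)=C([O-])c1cc(OC)ccc1OC.[K+] | intermediate
6 | 1-(2,5-dimethoxyphenyl)-2-methylprop-1-en-1-yl prop-2-enoate | C=CC(=O)OC(=C(C)C)c1cc(OC)ccc1OC | intermediate
7 | racemic (1R,4S)-1-(2,5-dimethoxyphenyl)-5,5-dimethyl-2-oxabicyclo[2.1.1]hexan-3-one (racemate; the (1R,4S) enantiomer is drawn) | O=C1O[C@]2(c3cc(OC)ccc3OC)C[C@H]1C2(C)C | intermediate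
8 | racemic (1S,3R)-3-(2,5-dimethoxyphenyl)-3-hydroxy-2,2-dimethylcyclobutane-1-carboxylic acid, hydroxyl and carboxyl cis (racemate; the (1S,3R) enantiomer is drawn) | OC(=O)[C@H]1C[C@](O)(c2cc(OC)ccc2OC)C1(C)C | intermediate
9 | 1-phenylethylamine, single enantiomer (amine stereocentre left unspecified in the SMILES of 9 and 10) | CC(N)c1ccccc1 | starting material
10 | 1-phenylethylammonium (1S,3R)-3-(2,5-dimethoxyphenyl)-3-hydroxy-2,2-dimethylcyclobutane-1-carboxylate | [O-]C(=O)[C@H]1C[C@](O)(c2cc(OC)ccc2OC)C1(C)C.CC([NH3+])c1ccccc1 | intermediate
11 | (1S,3R)-3-(2,5-dimethoxyphenyl)-3-hydroxy-2,2-dimethylcyclobutane-1-carboxylic acid, single enantiomer (formed in the flask, not isolated) | OC(=O)[C@H]1C[C@](O)(c2cc(OC)ccc2OC)C1(C)C | intermediate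
12 | 2-thioxopyridin-1(2H)-yl (1S,3R)-3-(2,5-dimethoxyphenyl)-3-hydroxy-2,2-dimethylcyclobutane-1-carboxylate, the Barton ester (formed in the flask, not isolated) | S=C1C=CC=CN1OC(=O)[C@H]2C[C@](O)(c3cc(OC)ccc3OC)C2(C)C | intermediate
13 | (1R)-1-(2,5-dimethoxyphenyl)-2,2-dimethylcyclobutan-1-ol | O[C@]1(c2cc(OC)ccc2OC)CCC1(C)C | intermediate
14 | angelic acid, (2Z)-2-methylbut-2-enoic acid | C/C=C(/C)C(=O)O | starting material
15 | angelic anhydride, (2Z)-2-methylbut-2-enoic anhydride (formed in the flask, not isolated) | C/C=C(/C)C(=O)OC(=O)C(/C)=C\C | intermediate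
16 | lithium (1R)-1-(2,5-dimethoxyphenyl)-2,2-dimethylcyclobutan-1-olate (formed in the flask, not isolated) | [Li+].[O-][C@]1(c2cc(OC)ccc2OC)CCC1(C)C | intermediate
17 | (1R)-1-(2,5-dimethoxyphenyl)-2,2-dimethylcyclobutyl (2Z)-2-methylbut-2-enoate | C/C=C(/C)C(=O)O[C@]1(c2cc(OC)ccc2OC)CCC1(C)C | intermediate
18 | (1R)-1-(3,6-dioxocyclohexa-1,4-dien-1-yl)-2,2-dimethylcyclobutyl (2Z)-2-methylbut-2-enoate | C/C=C(/C)C(=O)O[C@]1(C2=CC(=O)C=CC2=O)CCC1(C)C | intermediate
19 | succinic anhydride | O=C1CCC(=O)O1 | starting material
20 | 2,5-bis(trimethylsilyloxy)furan | C[Si](C)(C)Oc1ccc(O[Si](C)(C)C)o1 | intermediate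
21 | (1R)-1-[1,4-bis(trimethylsilyloxy)-5,8-dioxo-1,4,4a,5,8,8a-hexahydro-1,4-epoxynaphthalen-6-yl]-2,2-dimethylcyclobutyl (2Z)-2-methylbut-2-enoate, mixture of isomers at the four transient ring centres (formed in the flask, not isolated) | C/C=C(/C)C(=O)O[C@]1(C2=CC(=O)C3C(C2=O)C4(O[Si](C)(C)C)C=CC3(O[Si](C)(C)C)O4)CCC1(C)C | intermediate
22 | (1R)-1-(5,8-dihydroxy-1,4-dioxo-1,4-dihydronaphthalen-2-yl)-2,2-dimethylcyclobutyl (2Z)-2-methylbut-2-enoate, CNP0326301.1 | C/C=C(/C)C(=O)O[C@]1(C2=CC(=O)c3c(O)ccc(O)c3C2=O)CCC1(C)C | target

**Step count**

Total: 10 steps. Longest linear sequence: 9 steps (steps 1–8 and 10, from 1,4-dimethoxybenzene); step 9 is a one-step side branch.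

**Steps most likely to fail**

Step 3. The excited enol ester may relax or undergo a 1,3-acyl shift before the two alkenes meet, because the ester rests in the rotamer that holds them apart, and energy transfer to the twisted styrene may be slow. The fallback uses known chemistry and sets out from 1. Directed ortho-lithiation (n-BuLi, TMEDA, Et2O, 0 °C to rt) gives 2,5-dimethoxyphenyllithium F1. This adds to commercial 2,2-dimethylcyclobutanone (THF, −78 °C, water quench) to give racemic 1-(2,5-dimethoxyphenyl)-2,2-dimethylcyclobutan-1-ol F2. Its enantiomers are separated by preparative supercritical-fluid chromatography on an amylose carbamate chiral phase. The (1R) enantiomer is 13, where the route is rejoined at step 7.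

Step 7. Acylation of the congested alkoxide may be slow, so that Z-to-E isomerisation of the angeloyl group under prolonged basic conditions competes. The fallback sets out from 13 as its lithium alkoxide 16. It is acylated with the smaller and more reactive 2-[bis(2,2,2-trifluoroethoxy)phosphoryl]propanoyl chloride F3 (from the known acid with oxalyl chloride and catalytic DMF). This gives (1R)-1-(2,5-dimethoxyphenyl)-2,2-dimethylcyclobutyl 2-[bis(2,2,2-trifluoroethoxy)phosphoryl]propanoate F4. Still–Gennari olefination with acetaldehyde (KN(SiMe3)2, 18-crown-6, THF, −78 °C) then forms the Z trisubstituted alkene under kinetic control, so the geometry is created rather than preserved. The product is 17, and the route continues at step 8.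

Step 5. Both diastereomeric salts may co-crystallise, or neither may crystallise, so that no enrichment results. The fallback sets out from 7. The racemic lactone is separated by preparative supercritical-fluid chromatography on a chiral stationary phase into (1R,4S)-1-(2,5-dimethoxyphenyl)-5,5-dimethyl-2-oxabicyclo[2.1.1]hexan-3-one F5 and its antipode. Configuration would be assigned by anomalous-dispersion X-ray analysis. F5 is saponified under the conditions of step 4 to the single-enantiomer acid 11, which enters step 6 at the Barton ester stage.

**Further compounds**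

F1 | step 3 | 2,5-dimethoxyphenyllithium | [Li]c1cc(OC)ccc1OC
F2 | step 3 | racemic 1-(2,5-dimethoxyphenyl)-2,2-dimethylcyclobutan-1-ol | OC1(c2cc(OC)ccc2OC)CCC1(C)C
F3 | step 7 | 2-[bis(2,2,2-trifluoroethoxy)phosphoryl]propanoyl chloride | CC(C(=O)Cl)P(=O)(OCC(F)(F)F)OCC(F)(F)F
F4 | step 7 | (1R)-1-(2,5-dimethoxyphenyl)-2,2-dimethylcyclobutyl 2-[bis(2,2,2-trifluoroethoxy)phosphoryl]propanoate, both epimers at the phosphonate-bearing carbon | CC(C(=O)O[C@]1(c2cc(OC)ccc2OC)CCC1(C)C)P(=O)(OCC(F)(F)F)OCC(F)(F)F
F5 | step 5 | (1R,4S)-1-(2,5-dimethoxyphenyl)-5,5-dimethyl-2-oxabicyclo[2.1.1]hexan-3-one, single enantiomer | O=C1O[C@]2(c3cc(OC)ccc3OC)C[C@H]1C2(C)C
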